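(The data were generated by integration from invented constants; noise was put on by code.)

I have a stirred, closed vessel in which solid substrate dissolves slowly into starting material. With catalyst, reagent turns starting material into target and second substrate into second product, and catalyst without reagent turns target into over-reaction product. The dawn run is this same flask, followed so far.

| flask | solid substrate | reagent | second substrate | catalyst | remark | time |
|---|---|---|---|---|---|---|
| dawn | 0.042 M | 0.042 M | 0.042 M | 55 µM | the very flask that is asked about, followed so far |  |
| flask | 0.042 M | 0.0420 M | 0.0420 M | 55 µM |  | 10 h |

dawn run (percent of the solid substrate charged)

| time / min | target / % | over-reaction product / % |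
|---|---|---|
| 10.0 | 1.4 | 0 |
| 20.0 | 4.3 | 0.1 |
| 30.0 | 7.2 | 0.1 |
| 60.0 | 17.2 | 1.6 |
| 120 | 28.4 | 7.2 |

(scatter of a reading: 0.5 percentage points)

- as a solid, counted per litre of solution: solid substrate
- steps thought possible: starting material + reagent + catalyst -> catalyst + target; second substrate + reagent + catalyst -> catalyst + second product; catalyst + target -> catalyst + over-reaction product; solid substrate <-> starting material
- at the start none of the solid substrate is in solution
- starting material means what is dissolved; the solid is not counted in it

- amount of target in the flask at 10 h, in percent of the solid substrate charged
- amount of over-reaction product in the flask at 10 h, in percent of the solid substrate charged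
- amount of solid substrate in the flask at 10 h, in percent of the solid substrate charged (only what is still solid)
- amount of starting material in the flask at 10 h, in percent of the solid substrate charged

Between the last two readings, over-reaction product rose by 5.6 percentage points in 60.0 min while target averaged 22.8%. That reads as 0.246 h⁻¹, my spoil rate: the share of the standing target lost to over-reaction product per hour. It is a pseudo-first-order constant, read with a scatter of 0.5 points on each point.

The sum of target and over-reaction product stood at 35.6% and was climbing by 0.168 h⁻¹ of the charge. Reagent is shared with second substrate, so I guess an even split, with the sum stopping at 0.5 of the charge, reached at 2.86 h. A steady feed until then, with the spoil rate acting throughout, leaves target at 12.4% of the sum at 10 h. That is 6.22% target and 43.8% over-reaction product.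

The even split is the weak link, since the dawn readings hold no second product. So I try a stop at 0.7: the feed ends at 4.05 h and the share becomes 14.7%. The share rises from 12.4% to 14.7%, but the amounts are share times stop, so this stop gives 10.3% target and 59.7% over-reaction product, a move of 16 points in over-reaction product. The dawn readings do not test the stop, so the link stays weak; I commit to 6.22% target and 43.8% over-reaction product as a guess from the even split, with the higher pair as the other case I tried. The readings do not split the remainder between starting material and solid substrate.

The forecast puts more in over-reaction product than my 43.8%: it gives 13% target, 61% over-reaction product, 14% solid substrate and 11% starting material, with the words “Solubility is poorly determined”.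

This flask gives 8.23% target, 41.9% over-reaction product, 7.04% solid substrate and 42.8% starting material.

    starting material + reagent + catalyst → catalyst + target (k = 328 M⁻² s⁻¹)
    second substrate + reagent + catalyst → catalyst + second product (k = 67.7 M⁻² s⁻¹)
    catalyst + target → catalyst + over-reaction product (k = 1.10 M⁻¹ s⁻¹)
    solid substrate ⇌ starting material, rate k4*(cs4 - [starting material]) while solid is left; crystals form when [starting material] > cs4 (solubility = 18.0 mM, k = 2.95 × 10⁻⁴ s⁻¹)

In this flask, reagent is down to 0.551% of its charge at 5.00 h, and target stands at 23.9%. The spoil rate carries that to 6.99% at 10 h, where the flask holds 8.23%. Over the further 5.00 h to the neighbouring flask, read at 15 h with all amounts held, the same rate turns 8.23% into 2.41%. That neighbouring flask holds 2.77% target and 47.4% over-reaction product.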